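The readings cannot show the ligand that leaves, yet every exchange frees one. It can still be counted. Let a, b and c be complex with one exchanged, complex with two exchanged and complex with three exchanged, as fractions of the charge. Then n = a + 2b + 3c is leaving ligand per starting complex charged, e is incoming ligand charged per starting complex, and r = (e − n)/n is incoming over leaving ligand.

| flask | starting complex | incoming ligand | temperature | remark | time |
|---|---|---|---|---|---|
| zeta | 0.050 M | 0.034 M | −25 °C | run made earlier |  |
| alpha | 0.050 M | 0.56 M | 20 °C | run made earlier |  |
| epsilon | 0.036 M | 0.15 M | −25 °C | run made earlier |  |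
| violet | 0.050 M | 0.150 M | 5 °C |  | 80 min |
| teal | 0.10 M | 0.0400 M | 20 °C |  | 80 min |
| amber | 0.050 M | 0.150 M | 20 °C |  | 80 min |
| ochre | 0.10 M | 0.600 M | 60 °C |  | 80 min |
| blue | 0.015 M | 0.250 M | −20 °C |  | 80 min |

| run | time / min | complex with one exchanged / % | complex with two exchanged / % | complex with three exchanged / % |
|---|---|---|---|---|
| zeta | 60.0 | 0.2 | 0 | 1.1 |
| zeta | 150 | 1.9 | 0 | 1.1 |
| zeta | 300 | 4.2 | 0 | 0.4 |
| zeta | 720 | 7.1 | 0 | 0 |
| alpha | 20.0 | 39.0 | 41.7 | 2.5 |
| alpha | 40.0 | 41.1 | 40.6 | 7.2 |
| alpha | 60.0 | 41.4 | 39.1 | 8.1 |
| alpha | 80.0 | 40.2 | 36.4 | 10.3 |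
| epsilon | 180 | 11.5 | 1.9 | 1.1 |
| epsilon | 360 | 18.0 | 3.0 | 0.8 |
| epsilon | 600 | 26.7 | 6.1 | 0.7 |
| epsilon | 720 | 31.0 | 8.1 | 0 |

(each reading ± 1 percentage point)



- ranking by share of complex with one exchanged in all that became complex with one exchanged or complex with two exchanged or complex with three exchanged, from high to low, at 80 min (violet / teal / amber / ochre / blue)
- the share of complex with one exchanged in all that became complex with one exchanged or complex with two exchanged or complex with three exchanged of the flask you put first, at 80 min
- the share of complex with one exchanged in all that became complex with one exchanged or complex with two exchanged or complex with three exchanged of the flask you put last, at 80 min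

In alpha at 80.0 min, e is 11.2 and n is 1.44, so r is 6.78. The reading of b/a divided by r gives 0.133: this is the second-step quotient, a reading at 20 °C, to be used for a levelled flask at that temperature. Alpha's a reads as level, going from 39.0% to 40.2%.

In a levelled flask, at fixed temperature and starting complex, incoming ligand raises e, hence r, hence b/a. It also goes with the pace: from zeta to epsilon, where starting complex is lower too, ligand rises 4.41-fold and conversion at 720 min rises 5.51-fold, which reads as roughly first order.

Starting complex acts oppositely through e. Teal has e = 0.400, so incoming ligand is the limiting reagent. The first-step quotient read likewise in alpha is 0.452. With starting complex taken as unspent, that gives n near 0.256 and a share near 93.0%.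

Blue is taken as under kinetic control. Blue's ligand times time is 20.0 M min at −20 °C, against 27.0 M min for epsilon's first reading at −25 °C. Blue is therefore taken at that reading's share without c, 85.8%.

Ochre, with e = 6.00 and n taken as one, reckons near 60.0%, though what 60 °C does to the quotient stands in no run. Colder violet lags amber and stays above it, so the reckoning here runs teal, blue, violet, amber, ochre.

The forecast gave blue > teal > violet > amber > ochre, with 93% and 55%, since “That gives a statistical equilibrium with K≈0.14 per site, and a slow third step.”

The flasks give teal > blue > violet > amber > ochre, with 91.7% at the top and 37.4% at the bottom.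

    starting complex + incoming ligand ⇌ leaving ligand + complex with one exchanged (K = 0.580, k = 0.200 M⁻¹ min⁻¹, Ea = 51.0 kJ mol⁻¹, ΔH = −19.0 kJ mol⁻¹)
    complex with one exchanged + incoming ligand ⇌ leaving ligand + complex with two exchanged (K = 0.140, k = 0.810 M⁻¹ min⁻¹, Ea = 65.0 kJ mol⁻¹, ΔH = 21.0 kJ mol⁻¹)
    complex with two exchanged + incoming ligand ⇌ leaving ligand + complex with three exchanged (K = 0.110, k = 0.0100 M⁻¹ min⁻¹, Ea = 61.0 kJ mol⁻¹, ΔH = −51.0 kJ mol⁻¹)
    (constants at 20 °C)

Ochre parts from the reckoning. Its leaving ligand gives n = 1.18, so r is 4.10, and its b/a then gives a quotient of 0.394 at 60 °C, higher than alpha's 0.133 at 20 °C. The neighbouring flask is ochre with 1.0 M of incoming ligand, so e is 10.0 and n is 1.44. Its r of 5.94 with ochre's quotient reckons a share near 29.9% without c. That flask holds 23.8% complex with one exchanged, 55.7% complex with two exchanged and 2.95% complex with three exchanged, a share of 28.9%.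

Readings and results are simulated with constants of no real substance.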